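**Plan**

- Retrosynthesis: the C3–Br bond is cut first (electrophilic bromination), then C2–H is traced back to a C2 carboxyl group (a traceless ester), then the C2–C3 bond of the pyrrole ring is cut (aldol condensation), and finally N1–C2 (N-alkylation) and N–S (sulfonylation).
- Enabling feature: the benzene ring of commercial 2-amino-3,5-dibromobenzaldehyde 1 already holds N1 on C7a, the formyl carbon (the future C3) on C3a, and bromine on C5 and C7, so only C2 has to be brought in.
- Forward: N1 is tosylated, C2 is attached to N1 as a glycinate CH2, the pyrrole ring is closed by C2–C3 aldol condensation onto the formyl carbon, the tosyl and carboxyl groups are removed, and C3 is brominated last.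
- Stereochemistry: the target is achiral; the two stereocentres of the transient aldol adduct are erased on dehydration.

Key step: step 3

Remark on the chemistry: aldol adduct 6 is expected as a racemic mixture of diastereomers, so its SMILES is given without configuration; both isomers should converge on the same indole.

**Route**

Step 1
Reactants: 1 2-amino-3,5-dibromobenzaldehyde; 2 p-toluenesulfonyl chloride
Product: 3 N-(2,4-dibromo-6-formylphenyl)-4-methylbenzenesulfonamide
Conditions: TsCl (1.3 equiv), pyridine, DMAP (cat.), 80 °C
Reagents that add atoms: p-toluenesulfonyl chloride (compound 2), Cc1ccc(cc1)S(Cl)(=O)=O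
Why: Sulfonamide formation from an aniline and a sulfonyl chloride, with pyridine as nucleophilic catalyst and acid scavenger, should stop at the mono-sulfonamide because the two ortho substituents shield nitrogen from a second sulfonylation, and the aldehyde and the C–Br bonds are inert to these conditions.

Step 2
Reactants: 3 N-(2,4-dibromo-6-formylphenyl)-4-methylbenzenesulfonamide; 4 ethyl bromoacetate
Product: 5 ethyl N-(2,4-dibromo-6-formylphenyl)-N-tosylglycinate
Conditions: ethyl bromoacetate (1.2 equiv), K2CO3, DMF, 0 °C to rt
Reagents that add atoms: ethyl bromoacetate (compound 4), CCOC(=O)CBr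
Why: SN2 N-alkylation of the acidic sulfonamide N–H by a reactive alpha-bromo ester under mild carbonate conditions is standard, the aldol closure should be slow at or below room temperature, and any indole formed early would simply converge in step 3.

Step 3
Reactants: 5 ethyl N-(2,4-dibromo-6-formylphenyl)-N-tosylglycinate
Product: 7 ethyl 5,7-dibromo-1-tosylindole-2-carboxylate, via 3-hydroxyindoline aldol adduct 6 (not isolated)
Conditions: K2CO3, DMF, 90 °C
Reagents that add atoms: none
Why: Carbonate deprotonates the CH2 flanked by the ester and the sulfonamide nitrogen, and the ester enolate attacks the neighbouring formyl carbon to forge C2–C3, giving the 3-hydroxyindoline 6. Loss of water by an E1cB pathway (C2–H remains alpha to the ester) then aromatises the new ring to the indole. The closest known reaction type is the base-mediated intramolecular aldol condensation of N-sulfonyl-N-(2-formylaryl)glycinates to 1-sulfonylindole-2-carboxylates. The pyrrole ring closes in the 5-(enolexo)-exo-trig mode, which is stereoelectronically favoured. No stereocentre survives, so the only selectivity needed is chemoselective enolisation at the glycinate CH2: the aldehyde has no alpha hydrogen, and the sulfonyl group both acidifies the CH2 and keeps nitrogen from condensing with the aldehyde. The aldol addition is reversible but the dehydration to the aromatic ring is not, which should pull the equilibrium forward, and carbonate in DMF is not expected to touch the C–Br bonds.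

Step 4
Reactants: 7 ethyl 5,7-dibromo-1-tosylindole-2-carboxylate
Product: 8 5,7-dibromo-1H-indole-2-carboxylic acid
Conditions: KOH (excess), EtOH/H2O, reflux; then aq. HCl
Reagents that add atoms: KOH (potassium hydroxide), [K+].[OH-]
Why: Ester saponification (BAc2) and hydroxide cleavage of the N–S bond should occur in one operation, because the anion of an indole-2-carboxylate is a good leaving group from sulfur and the unactivated aryl bromides do not undergo substitution by hydroxide.

Step 5
Reactants: 8 5,7-dibromo-1H-indole-2-carboxylic acid
Product: 9 5,7-dibromo-1H-indole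
Conditions: Cu2O (cat.), quinoline, 200 °C
Reagents that add atoms: none
Why: Copper-mediated thermal protodecarboxylation of an indole-2-carboxylic acid (copper carboxylate, loss of CO2 to a 2-indolylcopper species, protonation) is the standard way to remove a 2-carboxyl group from halogenated indoles, and with catalytic copper and a short heating time the aryl bromides should survive.

Step 6
Reactants: 9 5,7-dibromo-1H-indole
Product: 10 3,5,7-tribromo-1H-indole
Conditions: NBS (1.0 equiv), DMF, 0 °C to rt, dark
Reagents that add atoms: N-bromosuccinimide, BrN1C(=O)CCC1=O
Why: Electrophilic aromatic substitution at C3, the enamine-like and most nucleophilic position of an N–H indole, should give the 3-bromide selectively with one equivalent of NBS, since the benzene ring is deactivated by its two bromines and C2 reacts only after C3 is filled.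

**Compound list**

1 | 2-amino-3,5-dibromobenzaldehyde | Nc1c(Br)cc(Br)cc1C=O | starting material
2 | p-toluenesulfonyl chloride | Cc1ccc(cc1)S(Cl)(=O)=O | starting material
3 | N-(2,4-dibromo-6-formylphenyl)-4-methylbenzenesulfonamide | Cc1ccc(cc1)S(=O)(=O)Nc1c(Br)cc(Br)cc1C=O | intermediate
4 | ethyl bromoacetate | CCOC(=O)CBr | starting material
5 | ethyl N-(2,4-dibromo-6-formylphenyl)-N-tosylglycinate | CCOC(=O)CN(c1c(Br)cc(Br)cc1C=O)S(=O)(=O)c1ccc(C)cc1 | intermediate
6 | ethyl 5,7-dibromo-3-hydroxy-1-tosylindoline-2-carboxylate (racemic, mixture of diastereomers, not isolated) | CCOC(=O)C1C(O)c2cc(Br)cc(Br)c2N1S(=O)(=O)c1ccc(C)cc1 | intermediate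
7 | ethyl 5,7-dibromo-1-tosylindole-2-carboxylate | CCOC(=O)c1cc2cc(Br)cc(Br)c2n1S(=O)(=O)c1ccc(C)cc1 | intermediate
8 | 5,7-dibromo-1H-indole-2-carboxylic acid | OC(=O)c1cc2cc(Br)cc(Br)c2[nH]1 | intermediate
9 | 5,7-dibromo-1H-indole | Brc1cc(Br)c2[nH]ccc2c1 | intermediate
10 | 3,5,7-tribromo-1H-indole | Brc1cc(Br)c2[nH]cc(Br)c2c1 | target

**Step count**

Total steps: 6. Longest linear sequence: 6 steps (from 1).

**Steps most likely to fail, with fallbacks**

Step 1. The nitrogen of 1 is flanked by bromine and formyl groups and is electron-poor, so sulfonylation may be sluggish or incomplete. Forcing conditions could bring on condensation at the aldehyde or double sulfonylation. The fallback changes the activating group on nitrogen to trifluoroacetyl and sets out from 1. Trifluoroacetic anhydride and pyridine in CH2Cl2 at 0 °C should give N-(2,4-dibromo-6-formylphenyl)-2,2,2-trifluoroacetamide F1. Alkylation of its acidic N–H with 4 (K2CO3, DMF, rt) should give ethyl N-(2,4-dibromo-6-formylphenyl)-N-(trifluoroacetyl)glycinate F2. Warming F2 with K2CO3 in DMF should bring about the same C2–C3 aldol condensation, with the labile N-trifluoroacetyl group lost in the same pot, to give ethyl 5,7-dibromo-1H-indole-2-carboxylate F3. Saponification of F3 (KOH, EtOH/H2O, reflux; then aq. HCl) returns to the route at 8.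

Step 3. The ring closure may stall at the aldol adduct, with retro-aldol reaction or loss of the sulfonyl group from nitrogen competing with the slow dehydration. The fallback separates addition from elimination and sets out from 5. A catalytic amount of DBU in THF at 0 °C should give the adduct 6, which is isolated. Methanesulfonyl chloride and Et3N in CH2Cl2 at 0 °C should convert its hydroxyl into ethyl 5,7-dibromo-3-(methanesulfonyloxy)-1-tosylindoline-2-carboxylate F4. Added DBU should then eliminate methanesulfonate under mild, non-equilibrating conditions, returning to the route at 7.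

Step 5. At the high temperature of the copper-mediated decarboxylation, reductive loss of bromine or aryl–aryl coupling may occur, or carbon dioxide may be lost incompletely. The fallback removes the carboxyl group during ring closure instead and sets out from 3. Alkylation with tert-butyl bromoacetate (K2CO3, DMF, rt) should give tert-butyl N-(2,4-dibromo-6-formylphenyl)-N-tosylglycinate F5. Trifluoroacetic acid in CH2Cl2 should cleave the tert-butyl ester to N-(2,4-dibromo-6-formylphenyl)-N-tosylglycine F6. Heating F6 with Ac2O, NaOAc and AcOH at about 120 °C should close the same C2–C3 bond in a Perkin-type condensation through the mixed anhydride. The resulting beta-acetoxy acid (or beta-lactone) should lose carbon dioxide in a decarboxylative elimination, as is known for the oxygen analogues that give benzofurans, to afford 5,7-dibromo-1-tosylindole F7 without any copper. Cleavage of the N–S bond (KOH, aqueous EtOH, reflux) returns to the route at 9.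

**Further compounds**

F1 | step 1 | N-(2,4-dibromo-6-formylphenyl)-2,2,2-trifluoroacetamide | O=Cc1cc(Br)cc(Br)c1NC(=O)C(F)(F)F
F2 | step 1 | ethyl N-(2,4-dibromo-6-formylphenyl)-N-(trifluoroacetyl)glycinate | CCOC(=O)CN(C(=O)C(F)(F)F)c1c(Br)cc(Br)cc1C=O
F3 | step 1 | ethyl 5,7-dibromo-1H-indole-2-carboxylate | CCOC(=O)c1cc2cc(Br)cc(Br)c2[nH]1
F4 | step 3 | ethyl 5,7-dibromo-3-(methanesulfonyloxy)-1-tosylindoline-2-carboxylate | CCOC(=O)C1C(OS(C)(=O)=O)c2cc(Br)cc(Br)c2N1S(=O)(=O)c1ccc(C)cc1
F5 | step 5 | tert-butyl N-(2,4-dibromo-6-formylphenyl)-N-tosylglycinate | CC(C)(C)OC(=O)CN(c1c(Br)cc(Br)cc1C=O)S(=O)(=O)c1ccc(C)cc1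
F6 | step 5 | N-(2,4-dibromo-6-formylphenyl)-N-tosylglycine | OC(=O)CN(c1c(Br)cc(Br)cc1C=O)S(=O)(=O)c1ccc(C)cc1
F7 | step 5 | 5,7-dibromo-1-tosylindole | Cc1ccc(cc1)S(=O)(=O)n1ccc2cc(Br)cc(Br)c21
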